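## The problem

Target **17** is an aromatic bisabolane: a benzene ring (C1–C6; C1 bears the side chain, C2 H, C3 OH, C4 CH3, C5 OH, C6 OAc) joined through C1 to the chain C7(=CH2)–C8H(O‑angeloyl)–C9H2–C10H=C11(CH3)2. No ring has to be closed; the bonds to be made are C1–C7 (arene to a 1,1‑disubstituted alkene) and C8–C9 (to the prenyl unit), and neither is hard in itself. There is one stereocentre, C8 (S), allylic to the C7 methylene; nothing else in the molecule can control it, so it must be set by a catalyst on a small fragment, and once esterified it must be kept away from Pd(0) and ionizing acid. The hard part is the arene: three phenolic oxygens in a 1,2,4 array (O6, O5, O3), of which only O6, the most hindered one between the side chain and O5–H, is acetylated. That aryl acetate is cleaved by nucleophiles, can migrate to the neighbouring O5 under base, and if lost exposes an air‑sensitive hydroxyhydroquinone; the angelate isomerizes to the (E)‑tiglate under nucleophilic or basic acylation; and the prenyl and styrene alkenes exclude hydrogenolysis, peracids, strong Lewis acids and boron halide ether cleavage, which leaves little room for three orthogonal phenol protecting groups. The feature the plan exploits: without the C6 acetoxy group the ring is a 5‑substituted 2‑methylresorcinol with a local twofold axis through C1 and C4, so C2–H and C6–H are equivalent, each is ortho to one hydroxyl and para to the other, and the only other activated carbon, C4, is blocked by the methyl group.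

## Retrosynthesis

**17 ⇒ 14 (cut the ring C6–O bond).** The acetoxy group is removed as a whole, which makes the forward step a C–H acetoxylation of resorcinol **14**. The neighbouring cuts are worse: cutting O6–acyl leads to a triol in which one of three phenols, the most hindered, would have to be chosen; cutting C1–C7 with the full oxygen pattern in place demands an arene whose three oxygens are already told apart. Precursor **14** has one oxygen and one acyl group fewer, a symmetric ring, and no base‑labile aryl acetate to carry through earlier steps. The forward reaction must oxidize only the phenol ring, at an H‑bearing carbon (either one gives **17**), and stop after one acetoxylation.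

**14 ⇒ 13 ⇒ 10 + 11 (cut two O–Si bonds, then the O8–acyl bond).** The angelate is put on alcohol **10** with angelic acid **11** while both phenols are silylated, because phenols would acylate faster than the hindered secondary alcohol. It is introduced after the C1–C7 coupling because an allylic ester would not be safe under Pd(0). The forward steps must acylate without Z→E isomerization and remove silicon without touching the angelate.

**10 ⇒ 3 + 9 (cut C1–C7).** An aryl–vinyl cross‑coupling joins symmetric boronate **3** to bromo‑alkenol **9**. The alternative C7–C8 cut needs an α‑arylvinyl metal and a β,γ‑unsaturated aldehyde that conjugates easily, and would set the stereocentre in the presence of the whole arene. The chosen cut lets C8 be made on a six‑carbon fragment. Boronate **3** comes from bis‑silyl ether **2** by C–H borylation at its only unhindered C–H, and **2** from 2‑methylresorcinol **1**; the same symmetry that serves the key step makes this fragment trivial.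

**9 ⇒ 8 ⇒ 6 ⇒ 4 (cut C10=C11, then C8–C9).** The prenyl terminus is made by cross‑metathesis of allyl carbinol **8**, and C8 is created by catalytic asymmetric allylation of 2‑bromoacrolein **6**, itself from acrolein **4**. Direct prenylation of **6** is not used because prenyl‑metal reagents react at their γ‑carbon and give the reverse‑prenyl isomer. The forward steps need enantiofacial control on a small enal and a metathesis that spares the bromoalkene.

## Roads not taken

Alternative 1: (the obvious route) Cut C1–C7 with all three oxygens already on the arene and distinguished by protecting groups. The key intermediate would be 1‑bromo‑2‑(methoxymethoxy)‑4‑methyl‑3,5‑bis(triisopropylsilyloxy)benzene A1; the forward key step is its borylation and Suzuki–Miyaura coupling with **9**, followed by angeloylation, acetal removal, acetylation of O6 and desilylation. The chosen plan is better because A1 must first be made from a symmetric arene by installing O6, protecting it orthogonally and then functionalizing C1 with a directing trick (C2 is the more activated carbon of a 1,2,4‑trioxygenated ring). That costs at least four extra operations, and every one of them exists only to distinguish oxygens that the key step never has to distinguish. A variant of this route is kept in reserve.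

Alternative 2: Cut the O6–acetyl bond: oxidize **14** to the hydroxyquinone A2 with a phenol‑to‑quinone oxidant, reduce it to the triol A3, and monoacetylate. The forward key step would be a regioselective acetylation of A3 at O6. The chosen plan is better because O6 is the most hindered of the three phenols and O5 is probably the most acidic, any base that drives acylation also drives O6⇄O5 acyl migration, and A3 is air‑sensitive. In the chosen step the oxygen arrives with its acetyl group, so the choice of hydroxyl never arises, and it is one step instead of three.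

Alternative 3: Cut the arene itself (C1–C6 and C2–C3). A 3‑alkoxy‑4‑methylcyclobutenedione A4 would be combined with a 2‑lithio‑1,3‑diene carrying C7–C11, the tertiary alkoxide trapped as acetate to give cyclobutenone A5, and A5 heated (Moore‑type electrocyclic ring opening and 6π closure). This gives a hydroquinone monoacetate in which O6 is acetylated and O3 free by mechanism. The chosen plan is better because the dienyllithium with the C8 stereocentre is as hard to make as the whole side chain, O5 arrives as an alkyl ether that needs acid to cleave next to a prenyl group and an aryl acetate, and the angelate would still have to be installed beside a free phenol.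

Key step: step 9

Remarks on the chemistry (assumptions):
- The [C@H] centre of the target SMILES is C8 with the (S) configuration (priorities O > C7 > C9 > H); the ester is the (Z)‑2‑methylbut‑2‑enoate (angelate).
- 2‑Bromoacrolein **6** does not store well and is therefore made from acrolein **4** and used fresh.
- The sense of induction in step 4 is taken over from aryl and α,β‑unsaturated aldehydes; if **6** were to bind the other way round, the (R)‑catalyst would be used instead.

## Steps

Step 1
Reactants: 1 2‑methylresorcinol (2‑methylbenzene‑1,3‑diol)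
Product: 2 1,3‑bis(triisopropylsilyloxy)‑2‑methylbenzene
Conditions: TIPSCl, imidazole, DMF, 40 °C
Reagents that add atoms: triisopropylsilyl chloride, CC(C)[Si](Cl)(C(C)C)C(C)C
Why: Imidazole‑promoted silylation of both phenols; triisopropylsilyl ethers are chosen because they should survive the aqueous base of step 6 and the heating of step 7 and leave with buffered fluoride in step 8.

Step 2
Reactants: 2 1,3‑bis(triisopropylsilyloxy)‑2‑methylbenzene
Product: 3 2‑[4‑methyl‑3,5‑bis(triisopropylsilyloxy)phenyl]‑4,4,5,5‑tetramethyl‑1,3,2‑dioxaborolane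
Conditions: [Ir(OMe)(cod)]2 (cat.), dtbpy (cat.), B2pin2, THF, 80 °C
Reagents that add atoms: bis(pinacolato)diboron, CC1(C)OB(B2OC(C)(C)C(C)(C)O2)OC1(C)C
Why: Iridium‑catalysed aromatic C–H borylation is sterically controlled; of the three ring C–H bonds of 2 only the one meta to both silyloxy groups (the future C1) has no ortho substituent, so a single symmetric boronate should form.

Step 3
Reactants: 4 acrolein (prop‑2‑enal)
Product: 6 2‑bromoacrolein (2‑bromoprop‑2‑enal), via 2,3‑dibromopropanal 5 (not isolated)
Conditions: Br2, CH2Cl2, −78 °C; then Et3N, −78 → 0 °C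
Reagents that add atoms: bromine, BrBr
Why: Bromine adds across the alkene and triethylamine then removes HBr from the acidic α‑position (bromination–dehydrobromination of an enal); the product is distilled and used at once.

Step 4
Reactants: 6 2‑bromoacrolein
Product: 8 (S)‑2‑bromohexa‑1,5‑dien‑3‑ol, via O‑pinacolboryl ether 7 (not isolated)
Conditions: allyl‑Bpin, (S)‑TRIP (5 mol %), toluene, −30 °C; aq. NaHCO3 work‑up
Reagents that add atoms: allylboronic acid pinacol ester, C=CCB1OC(C)(C)C(C)(C)O1
Why: Chiral phosphoric acid‑catalysed allylboration of an aldehyde through a closed six‑membered transition state forms C8–C9 and the C8 stereocentre under catalyst control. (S)‑TRIP is chosen by analogy with aryl and α,β‑unsaturated aldehydes (the (R)‑catalyst gives their (R)‑carbinols), so that allyl adds to the Si face and the (S)‑alcohol results; the borate ester 7 is hydrolysed on work‑up.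

Step 5
Reactants: 8 (S)‑2‑bromohexa‑1,5‑dien‑3‑ol
Product: 9 (S)‑2‑bromo‑6‑methylhepta‑1,5‑dien‑3‑ol
Conditions: Grubbs II (3 mol %), 2‑methyl‑2‑butene/CH2Cl2, 35 °C
Reagents that add atoms: 2‑methyl‑2‑butene, CC=C(C)C
Why: Olefin cross‑metathesis with 2‑methyl‑2‑butene turns the terminal vinyl group into the isopropylidene (prenyl) terminus; the electron‑poor, 1,1‑disubstituted bromoalkene should not enter the catalytic cycle and C8 is not touched.

Step 6
Reactants: 3 2‑[4‑methyl‑3,5‑bis(triisopropylsilyloxy)phenyl]‑4,4,5,5‑tetramethyl‑1,3,2‑dioxaborolane; 9 (S)‑2‑bromo‑6‑methylhepta‑1,5‑dien‑3‑ol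
Product: 10 (S)‑6‑methyl‑2‑[4‑methyl‑3,5‑bis(triisopropylsilyloxy)phenyl]hepta‑1,5‑dien‑3‑ol
Conditions: Pd(dppf)Cl2 (5 mol %), K3PO4, THF/H2O, 55 °C
Reagents that add atoms: none
Why: Suzuki–Miyaura coupling of an unhindered arylboronate with a 2‑bromoallylic alcohol forms C1–C7; the free hydroxyl is tolerated and the stereocentre is not involved.

Step 7
Reactants: 10 (S)‑6‑methyl‑2‑[4‑methyl‑3,5‑bis(triisopropylsilyloxy)phenyl]hepta‑1,5‑dien‑3‑ol; 11 angelic acid ((Z)‑2‑methylbut‑2‑enoic acid)
Product: 13 (S)‑6‑methyl‑2‑[4‑methyl‑3,5‑bis(triisopropylsilyloxy)phenyl]hepta‑1,5‑dien‑3‑yl (Z)‑2‑methylbut‑2‑enoate, via mixed anhydride 12 (not isolated)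
Conditions: 11, 2,4,6‑Cl3C6H2COCl, Et3N, toluene, rt; then 10, 75 °C
Reagents that add atoms: none
Why: Yamaguchi esterification through the preformed mixed anhydride 12 without a nucleophilic amine catalyst, the variant that delivers angelates with the (Z) geometry retained; the alcohol attacks the less hindered angeloyl carbonyl, and with both phenols silylated only O8 can be acylated.

Step 8
Reactants: 13 (S)‑6‑methyl‑2‑[4‑methyl‑3,5‑bis(triisopropylsilyloxy)phenyl]hepta‑1,5‑dien‑3‑yl (Z)‑2‑methylbut‑2‑enoate
Product: 14 (S)‑2‑(3,5‑dihydroxy‑4‑methylphenyl)‑6‑methylhepta‑1,5‑dien‑3‑yl (Z)‑2‑methylbut‑2‑enoate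
Conditions: TBAF, AcOH, THF, 0 °C
Reagents that add atoms: none
Why: Fluoride cleaves both aryl silyl ethers; acetic acid buffers fluoride and the phenoxides so that the angelate should be neither isomerized nor cleaved.

Step 9
Reactants: 14 (S)‑2‑(3,5‑dihydroxy‑4‑methylphenyl)‑6‑methylhepta‑1,5‑dien‑3‑yl (Z)‑2‑methylbut‑2‑enoate
Product: 17 (S)‑2‑(2‑acetoxy‑3,5‑dihydroxy‑4‑methylphenyl)‑6‑methylhepta‑1,5‑dien‑3‑yl (Z)‑2‑methylbut‑2‑enoate, via aryloxy‑λ3‑iodane 15 (not isolated), via acetoxy dienone 16 (not isolated)
Conditions: PhI(OAc)2 (0.9 equiv, slow addition), AcOH/CH2Cl2 (1:1), 0 °C, dark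
Reagents that add atoms: (diacetoxyiodo)benzene, CC(=O)OI(OC(C)=O)c1ccccc1
Why: Wessely‑type oxidative nuclear acetoxylation of a phenol with an iodine(III) diacetate: one phenolic OH of 14 exchanges for acetate on iodine to give the aryloxy‑λ3‑iodane 15, acetate adds to the ring carbon para to the iodine‑bound oxygen as iodobenzene leaves, and the resulting 4‑acetoxycyclohexa‑2,5‑dienone 16, which still carries H on the acetoxylated carbon, tautomerizes to the arene 17. The closest known reaction types are the Pb(IV)/I(III) acetoxylation of phenols to quinol acetates and the para‑oxygenation of para‑unsubstituted phenols by iodine(III) reagents. No ring is closed and no stereocentre is made; the sp3 carbon of 16 is lost on rearomatization and C8 is a spectator. The step needs three selectivities. Site: the electrophilic carbons of 15 are C2, C6 and C4; attack at either H‑bearing carbon, whichever hydroxyl carries iodine and whether para or ortho to it, gives the same constitution 17 because C2 and C6 of 14 are equivalent, and only attack at the methyl‑bearing C4 (a quaternary centre that cannot rearomatize) would be lost, which the preference of these oxidations for a free para position should disfavour. Chemoselectivity: the reagent engages only through O–I ligand exchange, so the prenyl alkene, the styrene (which sits meta to both hydroxyls and cannot form an extended quinone methide) and both esters should be spectators, and the large excess of acetic acid should capture the activated ring before the C10=C11 alkene can. Degree of oxidation: the acyloxy group makes 17 less electron‑rich than 14, and the oxidant is kept substoichiometric and added slowly so that unreacted 14 can be recovered and recycled. The oxygen arrives already acetylated under acidic, non‑nucleophilic conditions, so neither a choice among three hydroxyls nor base‑induced O6→O5 acyl migration arises.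

## Compound list

1 | 2‑methylresorcinol | Cc1c(O)cccc1O | starting material
2 | 1,3‑bis(triisopropylsilyloxy)‑2‑methylbenzene | Cc1c(O[Si](C(C)C)(C(C)C)C(C)C)cccc1O[Si](C(C)C)(C(C)C)C(C)C | intermediate
3 | 2‑[4‑methyl‑3,5‑bis(triisopropylsilyloxy)phenyl]‑4,4,5,5‑tetramethyl‑1,3,2‑dioxaborolane | Cc1c(O[Si](C(C)C)(C(C)C)C(C)C)cc(B2OC(C)(C)C(C)(C)O2)cc1O[Si](C(C)C)(C(C)C)C(C)C | intermediate
4 | acrolein | C=CC=O | starting material
5 | 2,3‑dibromopropanal (racemic, not isolated) | O=CC(Br)CBr | intermediate
6 | 2‑bromoacrolein | C=C(Br)C=O | intermediate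
7 | 2‑{[(3S)‑2‑bromohexa‑1,5‑dien‑3‑yl]oxy}‑4,4,5,5‑tetramethyl‑1,3,2‑dioxaborolane (not isolated) | C=C(Br)[C@H](CC=C)OB1OC(C)(C)C(C)(C)O1 | intermediate
8 | (S)‑2‑bromohexa‑1,5‑dien‑3‑ol | C=C(Br)[C@H](CC=C)O | intermediate
9 | (S)‑2‑bromo‑6‑methylhepta‑1,5‑dien‑3‑ol | C=C(Br)[C@H](CC=C(C)C)O | intermediate
10 | (S)‑6‑methyl‑2‑[4‑methyl‑3,5‑bis(triisopropylsilyloxy)phenyl]hepta‑1,5‑dien‑3‑ol | C=C(c1cc(O[Si](C(C)C)(C(C)C)C(C)C)c(C)c(O[Si](C(C)C)(C(C)C)C(C)C)c1)[C@H](CC=C(C)C)O | intermediate
11 | angelic acid, (Z)‑2‑methylbut‑2‑enoic acid | C/C=C(/C)C(=O)O | starting material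
12 | (Z)‑2‑methylbut‑2‑enoic 2,4,6‑trichlorobenzoic anhydride (not isolated) | C/C=C(/C)C(=O)OC(=O)c1c(Cl)cc(Cl)cc1Cl | intermediate
13 | (S)‑6‑methyl‑2‑[4‑methyl‑3,5‑bis(triisopropylsilyloxy)phenyl]hepta‑1,5‑dien‑3‑yl (Z)‑2‑methylbut‑2‑enoate | C=C(c1cc(O[Si](C(C)C)(C(C)C)C(C)C)c(C)c(O[Si](C(C)C)(C(C)C)C(C)C)c1)[C@H](CC=C(C)C)OC(=O)/C(C)=C\C | intermediate
14 | (S)‑2‑(3,5‑dihydroxy‑4‑methylphenyl)‑6‑methylhepta‑1,5‑dien‑3‑yl (Z)‑2‑methylbut‑2‑enoate | C=C(c1cc(O)c(C)c(O)c1)[C@H](CC=C(C)C)OC(=O)/C(C)=C\C | intermediate
15 | acetoxy(phenyl)‑λ3‑iodanyl ether of one phenolic oxygen of 14 (not isolated) | C=C(c1cc(O)c(C)c(OI(OC(C)=O)c2ccccc2)c1)[C@H](CC=C(C)C)OC(=O)/C(C)=C\C | intermediate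
16 | (3S)‑2‑(6‑acetoxy‑5‑hydroxy‑4‑methyl‑3‑oxocyclohexa‑1,4‑dien‑1‑yl)‑6‑methylhepta‑1,5‑dien‑3‑yl (Z)‑2‑methylbut‑2‑enoate (either configuration at ring C6, not isolated) | C=C(C1=CC(=O)C(C)=C(O)C1OC(C)=O)[C@H](CC=C(C)C)OC(=O)/C(C)=C\C | intermediate
17 | (S)‑2‑(2‑acetoxy‑3,5‑dihydroxy‑4‑methylphenyl)‑6‑methylhepta‑1,5‑dien‑3‑yl (Z)‑2‑methylbut‑2‑enoate | C=C(c1cc(O)c(C)c(O)c1OC(C)=O)[C@H](CC=C(C)C)OC(=O)/C(C)=C\C | target

## Step count and risk

Total: 9 steps. Longest linear sequence: 7 steps (4 → 6 → 8 → 9 → 10 → 13 → 14 → 17, steps 3–9); the arene branch (1 → 2 → 3, steps 1–2) joins at step 6.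

**Step 9 (key step).** Four processes could spoil it:
- delivery of acetate to the methyl‑bearing C4 instead of C2/C6, which leads to dearomatization that cannot be reversed;
- a second oxidation of the product (a further ligand exchange at O3 and loss of the acetyl on the way to the quinone level, or a second acetoxylation);
- capture of the activated ring by the C10=C11 alkene, or loss of a proton from the C4 methyl group;
- migration of the acetyl group from O6 to O5 if the work‑up is basic.

Fallback (known chemistry only; leaves the route at 2 and rejoins it at 17): the oxygen is placed on the arene before the coupling and kept apart from the other two by a protecting group. Bromination of 2 with NBS at one of its two equivalent activated positions should give 1‑bromo‑3‑methyl‑2,4‑bis(triisopropylsilyloxy)benzene F1. Bromine–lithium exchange (n‑BuLi, −78 °C), borylation with trimethyl borate and oxidation with H2O2 should give 3‑methyl‑2,4‑bis(triisopropylsilyloxy)phenol F2, whose hydroxyl is the future O6. Methoxymethylation gives 1‑(methoxymethoxy)‑3‑methyl‑2,4‑bis(triisopropylsilyloxy)benzene F3. Acetal‑directed ortho‑lithiation (the only ortho C–H is the future C1) and trapping with isopropoxy pinacolborane give the MOM‑protected arylboronate F4. Suzuki–Miyaura coupling of F4 with 9 gives the MOM‑protected allylic alcohol F5, and Yamaguchi acylation with 12 gives the MOM‑protected angelate F6. Acid‑catalysed methanolysis of the acetal (cat. HCl, MeOH/THF) gives the O6‑phenol F7, the only free hydroxyl in the molecule, which is acetylated (Ac2O, pyridine) to the bis‑silylated acetate F8. HF·pyridine then removes both silyl groups to give 17.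

**Step 4.** Enantiofacial discrimination may be poor for this small α‑bromo enal, which lacks the large aryl group the catalyst pocket usually recognizes, and the enal may oligomerize in the presence of acid. Fallback (leaves the route at 6, rejoins at 8): zinc‑mediated Barbier allylation of 6 with allyl bromide gives racemic 2‑bromohexa‑1,5‑dien‑3‑ol F9. Buffered Dess–Martin oxidation gives 2‑bromohexa‑1,5‑dien‑3‑one F10, kept cold to prevent conjugation of the skipped alkene. Corey–Bakshi–Shibata reduction with the (R)‑oxazaborolidine and catecholborane, in which the α‑bromovinyl group acts as the large substituent, should give 8.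

**Step 7.** The angeloyl unit may isomerize to tigloyl in the activated acyl species (reversible conjugate addition of chloride or amine), and acylation of the hindered allylic alcohol may be slow at a temperature the mixed anhydride tolerates. Fallback (leaves the route at 10, rejoins at 13): the (Z)‑alkene is built on the ester instead of being carried in. Carbodiimide acylation of 10 with the Still–Gennari phosphonopropionic acid gives the 2‑[bis(2,2,2‑trifluoroethoxy)phosphoryl]propanoate F11. Deprotonation with KHMDS/18‑crown‑6 at −78 °C and olefination with acetaldehyde should give 13 with kinetic (Z) selectivity.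

**Step 6.** Protodeboronation of the electron‑rich boronate, partial loss of a silyl group to aqueous base, or β‑hydride loss from the alkenylpalladium intermediate may erode the coupling. Fallback (leaves the route at 3 and 9, rejoins at 10): C1–C7 is made by carbometalation instead of cross‑coupling. Copper(II) bromide converts 3 into 5‑bromo‑2‑methyl‑1,3‑bis(triisopropylsilyloxy)benzene F12. Dehydrobromination of 9 with excess LDA gives (S)‑6‑methylhept‑5‑en‑1‑yn‑3‑ol F13. The Grignard reagent from F12 is added to the magnesium alkoxide of F13 under CuI catalysis; anti‑carbomagnesiation places the aryl group on the internal alkyne carbon through the alkoxide chelate, and protonolysis gives 10.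

## Further compounds

F1 | step 9 | 1‑bromo‑3‑methyl‑2,4‑bis(triisopropylsilyloxy)benzene | Cc1c(O[Si](C(C)C)(C(C)C)C(C)C)ccc(Br)c1O[Si](C(C)C)(C(C)C)C(C)C
F2 | step 9 | 3‑methyl‑2,4‑bis(triisopropylsilyloxy)phenol | Cc1c(O[Si](C(C)C)(C(C)C)C(C)C)ccc(O)c1O[Si](C(C)C)(C(C)C)C(C)C
F3 | step 9 | 1‑(methoxymethoxy)‑3‑methyl‑2,4‑bis(triisopropylsilyloxy)benzene | COCOc1ccc(O[Si](C(C)C)(C(C)C)C(C)C)c(C)c1O[Si](C(C)C)(C(C)C)C(C)C
F4 | step 9 | 2‑[2‑(methoxymethoxy)‑4‑methyl‑3,5‑bis(triisopropylsilyloxy)phenyl]‑4,4,5,5‑tetramethyl‑1,3,2‑dioxaborolane | COCOc1c(B2OC(C)(C)C(C)(C)O2)cc(O[Si](C(C)C)(C(C)C)C(C)C)c(C)c1O[Si](C(C)C)(C(C)C)C(C)C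
F5 | step 9 | (S)‑2‑[2‑(methoxymethoxy)‑4‑methyl‑3,5‑bis(triisopropylsilyloxy)phenyl]‑6‑methylhepta‑1,5‑dien‑3‑ol | C=C(c1cc(O[Si](C(C)C)(C(C)C)C(C)C)c(C)c(O[Si](C(C)C)(C(C)C)C(C)C)c1OCOC)[C@H](CC=C(C)C)O
F6 | step 9 | (S)‑2‑[2‑(methoxymethoxy)‑4‑methyl‑3,5‑bis(triisopropylsilyloxy)phenyl]‑6‑methylhepta‑1,5‑dien‑3‑yl (Z)‑2‑methylbut‑2‑enoate | C=C(c1cc(O[Si](C(C)C)(C(C)C)C(C)C)c(C)c(O[Si](C(C)C)(C(C)C)C(C)C)c1OCOC)[C@H](CC=C(C)C)OC(=O)/C(C)=C\C
F7 | step 9 | (S)‑2‑[2‑hydroxy‑4‑methyl‑3,5‑bis(triisopropylsilyloxy)phenyl]‑6‑methylhepta‑1,5‑dien‑3‑yl (Z)‑2‑methylbut‑2‑enoate | C=C(c1cc(O[Si](C(C)C)(C(C)C)C(C)C)c(C)c(O[Si](C(C)C)(C(C)C)C(C)C)c1O)[C@H](CC=C(C)C)OC(=O)/C(C)=C\C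
F8 | step 9 | (S)‑2‑[2‑acetoxy‑4‑methyl‑3,5‑bis(triisopropylsilyloxy)phenyl]‑6‑methylhepta‑1,5‑dien‑3‑yl (Z)‑2‑methylbut‑2‑enoate | C=C(c1cc(O[Si](C(C)C)(C(C)C)C(C)C)c(C)c(O[Si](C(C)C)(C(C)C)C(C)C)c1OC(C)=O)[C@H](CC=C(C)C)OC(=O)/C(C)=C\C
F9 | step 4 | racemic 2‑bromohexa‑1,5‑dien‑3‑ol | C=C(Br)C(O)CC=C
F10 | step 4 | 2‑bromohexa‑1,5‑dien‑3‑one | C=C(Br)C(=O)CC=C
F11 | step 7 | (S)‑6‑methyl‑2‑[4‑methyl‑3,5‑bis(triisopropylsilyloxy)phenyl]hepta‑1,5‑dien‑3‑yl 2‑[bis(2,2,2‑trifluoroethoxy)phosphoryl]propanoate (either configuration at the phosphonate α‑carbon) | C=C(c1cc(O[Si](C(C)C)(C(C)C)C(C)C)c(C)c(O[Si](C(C)C)(C(C)C)C(C)C)c1)[C@H](CC=C(C)C)OC(=O)C(C)P(=O)(OCC(F)(F)F)OCC(F)(F)F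
F12 | step 6 | 5‑bromo‑2‑methyl‑1,3‑bis(triisopropylsilyloxy)benzene | Cc1c(O[Si](C(C)C)(C(C)C)C(C)C)cc(Br)cc1O[Si](C(C)C)(C(C)C)C(C)C
F13 | step 6 | (S)‑6‑methylhept‑5‑en‑1‑yn‑3‑ol | C#C[C@H](CC=C(C)C)O
A1 | alternative 1 | 1‑bromo‑2‑(methoxymethoxy)‑4‑methyl‑3,5‑bis(triisopropylsilyloxy)benzene | COCOc1c(Br)cc(O[Si](C(C)C)(C(C)C)C(C)C)c(C)c1O[Si](C(C)C)(C(C)C)C(C)C
A2 | alternative 2 | (S)‑2‑(5‑hydroxy‑4‑methyl‑3,6‑dioxocyclohexa‑1,4‑dien‑1‑yl)‑6‑methylhepta‑1,5‑dien‑3‑yl (Z)‑2‑methylbut‑2‑enoate | C=C(C1=CC(=O)C(C)=C(O)C1=O)[C@H](CC=C(C)C)OC(=O)/C(C)=C\C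
A3 | alternative 2 | (S)‑6‑methyl‑2‑(2,3,5‑trihydroxy‑4‑methylphenyl)hepta‑1,5‑dien‑3‑yl (Z)‑2‑methylbut‑2‑enoate | C=C(c1cc(O)c(C)c(O)c1O)[C@H](CC=C(C)C)OC(=O)/C(C)=C\C
A4 | alternative 3 | 3‑tert‑butoxy‑4‑methylcyclobut‑3‑ene‑1,2‑dione | CC1=C(OC(C)(C)C)C(=O)C1=O
A5 | alternative 3 | 4‑acetoxy‑3‑tert‑butoxy‑4‑[(4S)‑4‑(tert‑butyldimethylsilyloxy)‑7‑methyl‑3‑methyleneocta‑1,6‑dien‑2‑yl]‑2‑methylcyclobut‑2‑en‑1‑one (either configuration at ring C4) | CC1=C(OC(C)(C)C)C(OC(C)=O)(C(=C)C(=C)[C@H](CC=C(C)C)O[Si](C)(C)C(C)(C)C)C1=O
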